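## Retrosynthetic overview

1. Target 17 ⇐ bis-epoxy alcohol 16 by Z-retentive angeloylation of the C2 hydroxyl with the preformed mixed anhydride 9.
2. 16 ⇐ dienol 14: both oxiranes (C3–C4 and C10–C11) are closed in one flask, the ring one by delivery from the C2 hydroxyl, the side-chain one by a chiral dioxirane; this creates C3, C4 and C10.
3. 14 ⇐ enone 10 by α'-hydroxylation, Mitsunobu inversion with acetic acid and Luche reduction, which builds the all-cis C6/C1/C2 array.
4. 10 ⇐ (R)-carvone 1 by ene chlorination, N-oxide oxidation, Brown allylation (sets C8), cross-metathesis and angeloylation with 9 (made once from angelic acid 8).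
5. Ring order: the cyclohexane comes intact from carvone; the two epoxides are formed last and together.

Convention and assumption: commercial (R)-(−)-carvone of ≥98% ee is used. Bisabolane-type locants are used from 7 on: ring C1–C6 with C6 bearing the side chain, C1 the acetoxy carbon, C2 the angeloyloxy carbon, C3 the methyl-bearing carbon; side chain C7(=C14H2)–C8–C9–C10–C11. "Angeloyl" means (2Z)-2-methylbut-2-enoyl. The C3 descriptor is R in the free C2 alcohols 15 and 16 and S in the C2 esters; this is only a change of CIP priorities, the geometry is the same.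

## Route

Step 1
Reactants: 1 (R)-(−)-carvone
Product: 2 (5R)-5-(3-chloroprop-1-en-2-yl)-2-methylcyclohex-2-en-1-one
Conditions: Ca(OCl)2, solid CO2, CH2Cl2–H2O, 0 to 20 °C
Reagents that add atoms: calcium hypochlorite, [Ca+2].[O-]Cl.[O-]Cl
Why: Ene-type allylic chlorination by HOCl made in the flask attacks only the electron-rich isopropenyl group (chlorine on the terminal carbon, double bond shifted), leaving the deactivated enone olefin and the stereocentre untouched.

Step 2
Reactants: 2 (5R)-5-(3-chloroprop-1-en-2-yl)-2-methylcyclohex-2-en-1-one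
Product: 3 2-[(1R)-4-methyl-5-oxocyclohex-3-en-1-yl]prop-2-enal
Conditions: Me3NO (anhydrous), NaI (10 mol%), DMSO, 20 to 40 °C
Reagents that add atoms: trimethylamine N-oxide, C[N+](C)(C)[O-]
Why: Ganem oxidation (a Kornblum-type process): the N-oxide oxygen displaces the allylic halide and the alkoxyammonium salt loses trimethylamine to give the 2-substituted acrolein; the C–H at the ring stereocentre is only vinylogously acidic and is not removed by trimethylamine at 40 °C.

Step 3
Reactants: 3 2-[(1R)-4-methyl-5-oxocyclohex-3-en-1-yl]prop-2-enal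
Product: 5 (5R)-5-[(3S)-3-hydroxyhexa-1,5-dien-2-yl]-2-methylcyclohex-2-en-1-one, via borinate ester 4 (not isolated)
Conditions: (−)-Ipc2B(allyl) (1 M in pentane), Et2O, −78 °C; then HOCH2CH2NH2, 20 °C
Reagents that add atoms: (−)-B-allyldiisopinocampheylborane (from (+)-α-pinene), C=CCB([C@@H]1C[C@@H]2C[C@H]([C@H]1C)C2(C)C)[C@@H]1C[C@@H]2C[C@H]([C@H]1C)C2(C)C
Why: Brown asymmetric allylboration through a closed chair transition state adds allyl to the Si face of the aldehyde (reagent control, giving 8S), and at −78 °C the aldehyde reacts far faster than the enone carbonyl.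

Step 4
Reactants: 5 (5R)-5-[(3S)-3-hydroxyhexa-1,5-dien-2-yl]-2-methylcyclohex-2-en-1-one; 6 2-methylbut-2-ene
Product: 7 (6R,8S)-8-hydroxybisabola-3,7(14),10-trien-2-one
Conditions: RuCl2(=CHPh)(PCy3)(H2IMes) (second-generation Grubbs catalyst, 3 mol%), excess 6, CH2Cl2, 40 °C
Reagents that add atoms: none
Why: Olefin cross-metathesis exchanges the methylene of the monosubstituted vinyl group for the isopropylidene of 6, while the 1,1-disubstituted and enone olefins are too hindered or electron-poor to react; no stereocentre is touched.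

Step 5
Reactants: 8 angelic acid
Product: 9 (2Z)-2-methylbut-2-enoic 2,4,6-trichlorobenzoic anhydride
Conditions: 2,4,6-Cl3C6H2COCl (1.0 equiv), Et3N (1.05 equiv), PhMe, 20 °C, 2 h; Et3N·HCl filtered off under argon; kept as a dry PhMe stock solution at −20 °C (one batch serves steps 6 and 11)
Reagents that add atoms: 2,4,6-trichlorobenzoyl chloride, O=C(Cl)c1c(Cl)cc(Cl)cc1Cl
Why: Yamaguchi mixed-anhydride formation: the triethylammonium angelate is O-acylated by the hindered aroyl chloride, and because no nucleophilic catalyst or conjugate addition is involved the Z geometry is kept.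

Step 6
Reactants: 7 (6R,8S)-8-hydroxybisabola-3,7(14),10-trien-2-one; 9 (2Z)-2-methylbut-2-enoic 2,4,6-trichlorobenzoic anhydride
Product: 10 (6R,8S)-8-angeloyloxybisabola-3,7(14),10-trien-2-one
Conditions: 9 (1.5 equiv), Et3N (1.5 equiv), PhMe, 80 °C
Reagents that add atoms: none
Why: Yamaguchi-type esterification: the C8 hydroxyl attacks the less hindered angeloyl carbonyl of the mixed anhydride, with retention at C8, and the absence of a nucleophilic catalyst prevents equilibration of the angelate to the tiglate.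

Step 7
Reactants: 10 (6R,8S)-8-angeloyloxybisabola-3,7(14),10-trien-2-one
Product: 12 (1S,6S,8S)-8-angeloyloxy-1-hydroxybisabola-3,7(14),10-trien-2-one, via sodium dienolate 11 (not isolated)
Conditions: NaN(SiMe3)2 (1.1 equiv), THF, −78 °C; then 2-(phenylsulfonyl)-3-phenyloxaziridine, −78 °C; AcOH quench at −78 °C
Reagents that add atoms: 2-(phenylsulfonyl)-3-phenyloxaziridine (Davis oxaziridine), O=S(=O)(c1ccccc1)N1OC1c1ccccc1
Why: Kinetic α'-deprotonation gives the cross-conjugated dienolate, and Davis enolate oxidation delivers oxygen anti to the bulky C6 side chain, giving the trans hydroxy ketone.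

Step 8
Reactants: 12 (1S,6S,8S)-8-angeloyloxy-1-hydroxybisabola-3,7(14),10-trien-2-one
Product: 13 (1R,6S,8S)-1-acetoxy-8-angeloyloxybisabola-3,7(14),10-trien-2-one
Conditions: PPh3, DIAD, AcOH, PhMe, 0 to 20 °C
Reagents that add atoms: acetic acid, CC(=O)O
Why: Mitsunobu esterification displaces the oxyphosphonium group by acetate in an SN2 step activated by the adjacent carbonyl, inverting C1 so that the acetate is cis to the side chain.

Step 9
Reactants: 13 (1R,6S,8S)-1-acetoxy-8-angeloyloxybisabola-3,7(14),10-trien-2-one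
Product: 14 (1R,2S,6S,8S)-1-acetoxy-8-angeloyloxybisabola-3,7(14),10-trien-2-ol
Conditions: NaBH4, CeCl3·7H2O, MeOH, −78 °C; pH 7 buffer quench at −78 °C
Reagents that add atoms: none
Why: Luche 1,2-reduction delivers hydride axially, anti to the axial C1 acetoxy group (as in carvone to cis-carveol), so the new equatorial C2 hydroxyl is cis to both the acetate and the side chain; the cold neutral quench avoids acetyl migration.

Step 10
Reactants: 14 (1R,2S,6S,8S)-1-acetoxy-8-angeloyloxybisabola-3,7(14),10-trien-2-ol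
Product: 16 (1R,2R,3R,4S,6S,8S,10S)-1-acetoxy-8-angeloyloxy-3,4:10,11-diepoxybisabol-7(14)-en-2-ol, via ring monoepoxide 15 (not isolated)
Conditions: VO(acac)2 (5 mol%), t-BuOOH (1.3 equiv, decane), PhMe, 0 to 20 °C; then, same flask, ent-Shi ketone (enantiomer of the D-fructose-derived ketone, 3 equiv), KHSO5 (as 2KHSO5·KHSO4·K2SO4), NaHCO3 buffer (pH 8), MeCN–CH2(OMe)2–aq. Na2EDTA, 0 °C
Reagents that add atoms: tert-butyl hydroperoxide, CC(C)(C)OO; potassium peroxymonosulfate, [K+].[O-]S(=O)(=O)OO
Why: Proposed new method: two known oxygen transfers are run back to back in one flask; first the vanadate ester of the C2 hydroxyl (pentavalent vanadium) delivers oxygen from t-BuOOH to the same face of the C3=C4 olefin (Sharpless–Michaelson hydroxyl-directed epoxidation, the only way onto the crowded all-cis face, fixing C3 and C4); then, after the EDTA buffer sequesters the vanadium, the dioxirane of the ent-Shi ketone epoxidises the remaining trisubstituted prenyl olefin through the spiro transition state (Shi epoxidation, the mirror image of the R-selective D-fructose catalyst, setting 10S); the 1,1-disubstituted and angelate olefins are too slow to compete; the closest precedents are these two reactions run separately.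

Step 11
Reactants: 16 (1R,2R,3R,4S,6S,8S,10S)-1-acetoxy-8-angeloyloxy-3,4:10,11-diepoxybisabol-7(14)-en-2-ol; 9 (2Z)-2-methylbut-2-enoic 2,4,6-trichlorobenzoic anhydride
Product: 17 (1R,2R,3S,4S,6S,8S,10S)-1-acetoxy-2,8-bis(angeloyloxy)-3,4:10,11-diepoxybisabol-7(14)-ene (CNP0118696.1)
Conditions: 9 (2 equiv), Et3N (2 equiv), PhMe, 75 °C
Reagents that add atoms: none
Why: Yamaguchi-type esterification with the mixed anhydride acylates the hindered C2 hydroxyl with retention and without Z to E isomerisation, and the amine buffers the liberated aroic acid so that both epoxides survive.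

## Compound list

1 | (R)-(−)-carvone, (5R)-2-methyl-5-(prop-1-en-2-yl)cyclohex-2-en-1-one | C=C(C)[C@@H]1CC=C(C)C(=O)C1 | starting material
2 | (5R)-5-(3-chloroprop-1-en-2-yl)-2-methylcyclohex-2-en-1-one | C=C(CCl)[C@@H]1CC=C(C)C(=O)C1 | intermediate
3 | 2-[(1R)-4-methyl-5-oxocyclohex-3-en-1-yl]prop-2-enal | C=C(C=O)[C@@H]1CC=C(C)C(=O)C1 | intermediate
4 | O-diisopinocampheylboryl (borinate) ester of 5 (not isolated) | C=C([C@H](CC=C)OB([C@@H]1C[C@@H]2C[C@H]([C@H]1C)C2(C)C)[C@@H]1C[C@@H]2C[C@H]([C@H]1C)C2(C)C)[C@@H]1CC=C(C)C(=O)C1 | intermediate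
5 | (5R)-5-[(3S)-3-hydroxyhexa-1,5-dien-2-yl]-2-methylcyclohex-2-en-1-one | C=C([C@H](CC=C)O)[C@@H]1CC=C(C)C(=O)C1 | intermediate
6 | 2-methylbut-2-ene | CC=C(C)C | starting material
7 | (6R,8S)-8-hydroxybisabola-3,7(14),10-trien-2-one | C=C([C@H](CC=C(C)C)O)[C@@H]1CC=C(C)C(=O)C1 | intermediate
8 | angelic acid, (2Z)-2-methylbut-2-enoic acid | C/C=C(/C)C(=O)O | starting material
9 | (2Z)-2-methylbut-2-enoic 2,4,6-trichlorobenzoic anhydride | C/C=C(/C)C(=O)OC(=O)c1c(Cl)cc(Cl)cc1Cl | intermediate
10 | (6R,8S)-8-angeloyloxybisabola-3,7(14),10-trien-2-one | C=C([C@H](CC=C(C)C)OC(=O)/C(C)=C\C)[C@@H]1CC=C(C)C(=O)C1 | intermediate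
11 | sodium C1=C2 dienolate of 10 (not isolated) | C=C([C@H](CC=C(C)C)OC(=O)/C(C)=C\C)[C@@H]1CC=C(C)C([O-])=C1.[Na+] | intermediate
12 | (1S,6S,8S)-8-angeloyloxy-1-hydroxybisabola-3,7(14),10-trien-2-one (hydroxyl trans to side chain) | C=C([C@H](CC=C(C)C)OC(=O)/C(C)=C\C)[C@@H]1CC=C(C)C(=O)[C@H]1O | intermediate
13 | (1R,6S,8S)-1-acetoxy-8-angeloyloxybisabola-3,7(14),10-trien-2-one (acetate cis to side chain) | C=C([C@H](CC=C(C)C)OC(=O)/C(C)=C\C)[C@@H]1CC=C(C)C(=O)[C@@H]1OC(C)=O | intermediate
14 | (1R,2S,6S,8S)-1-acetoxy-8-angeloyloxybisabola-3,7(14),10-trien-2-ol (all-cis) | C=C([C@H](CC=C(C)C)OC(=O)/C(C)=C\C)[C@@H]1CC=C(C)[C@H](O)[C@@H]1OC(C)=O | intermediate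
15 | (1R,2R,3R,4S,6S,8S)-1-acetoxy-8-angeloyloxy-3,4-epoxybisabola-7(14),10-dien-2-ol (not isolated) | C=C([C@H](CC=C(C)C)OC(=O)/C(C)=C\C)[C@@H]1C[C@@H]2O[C@]2(C)[C@H](O)[C@@H]1OC(C)=O | intermediate
16 | (1R,2R,3R,4S,6S,8S,10S)-1-acetoxy-8-angeloyloxy-3,4:10,11-diepoxybisabol-7(14)-en-2-ol | C=C([C@H](C[C@@H]1OC1(C)C)OC(=O)/C(C)=C\C)[C@@H]1C[C@@H]2O[C@]2(C)[C@H](O)[C@@H]1OC(C)=O | intermediate
17 | (1R,2R,3S,4S,6S,8S,10S)-1-acetoxy-2,8-bis(angeloyloxy)-3,4:10,11-diepoxybisabol-7(14)-ene (CNP0118696.1) | C=C([C@H](C[C@@H]1OC1(C)C)OC(=O)/C(C)=C\C)[C@@H]1C[C@@H]2O[C@]2(C)[C@H](OC(=O)/C(C)=C\C)[C@@H]1OC(C)=O | target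

## Step count and risks

Total step count: 11. Longest linear sequence: 10 steps (steps 1 to 4 and 6 to 11, from 1 to 17); step 5 is a one-step side branch that supplies 9.

Steps most likely to fail:

Step 10 (one-flask double epoxidation). The weak points are the basic aqueous dioxirane stage acting on a free cis hydroxy acetate (acetyl migration from C1 to C2), a sluggish vanadium stage on the equatorial C2 hydroxyl, and possible over-oxidation of the C7=C14 olefin. The fallback sets out from 14 and comes back at 17. Run only the VO(acac)2/t-BuOOH stage and isolate the ring monoepoxide 15. Acylate its C2 hydroxyl with the mixed anhydride 9 (Et3N, PhMe, 75 °C) to give (1R,2R,3S,4S,6S,8S)-1-acetoxy-2,8-bis(angeloyloxy)-3,4-epoxybisabola-7(14),10-diene F1, which has no free hydroxyl left. Then epoxidise the prenyl olefin of F1 with catalytic ent-Shi ketone and KHSO5 under the K2CO3-buffered conditions (pH 10.5, 0 °C, short reaction time). This gives 17 directly and bypasses 16; the order of acylation and side-chain epoxidation is reversed.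

Step 8 (Mitsunobu inversion at a hindered α-ketol). No reaction, or elimination followed by aromatisation to a phenol, are the likely failures. The fallback sets out from 10 and comes back at 13. Regenerate the dienolate 11 from 10 as in step 7 and quench it with N-bromosuccinimide at −78 °C to give (1S,6S,8S)-8-angeloyloxy-1-bromobisabola-3,7(14),10-trien-2-one F2, with bromine anti to the side chain. Displace the bromide with CsOAc and 18-crown-6 in toluene; SN2 at the α-keto carbon inverts C1 and gives 13. The alcohol 12 and the Mitsunobu reaction are avoided.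

Step 11 (angeloylation of the hindered C2 hydroxyl between a fully substituted epoxide carbon and a cis acetate). Sluggish acylation or Z to E isomerisation are the risks. The fallback sets out from 16 and comes back at 17, building the Z olefin on the ester instead of transferring it. Esterify 16 with 2-[bis(2,2,2-trifluoroethoxy)phosphoryl]propanoic acid (DCC, catalytic DMAP, CH2Cl2, 0 °C) to give (1R,2R,3S,4S,6S,8S,10S)-1-acetoxy-8-angeloyloxy-2-{2-[bis(2,2,2-trifluoroethoxy)phosphoryl]propanoyloxy}-3,4:10,11-diepoxybisabol-7(14)-ene F3, a mixture of epimers at the phosphonate carbon. Treat F3 with KN(SiMe3)2 and 18-crown-6 in THF at −78 °C, then acetaldehyde; the Still–Gennari olefination gives the (Z)-2-methylbut-2-enoate, which is 17.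

Further compounds
F1 | step 10 | (1R,2R,3S,4S,6S,8S)-1-acetoxy-2,8-bis(angeloyloxy)-3,4-epoxybisabola-7(14),10-diene | C=C([C@H](CC=C(C)C)OC(=O)/C(C)=C\C)[C@@H]1C[C@@H]2O[C@]2(C)[C@H](OC(=O)/C(C)=C\C)[C@@H]1OC(C)=O
F2 | step 8 | (1S,6S,8S)-8-angeloyloxy-1-bromobisabola-3,7(14),10-trien-2-one | C=C([C@H](CC=C(C)C)OC(=O)/C(C)=C\C)[C@@H]1CC=C(C)C(=O)[C@H]1Br
F3 | step 11 | (1R,2R,3S,4S,6S,8S,10S)-1-acetoxy-8-angeloyloxy-2-{2-[bis(2,2,2-trifluoroethoxy)phosphoryl]propanoyloxy}-3,4:10,11-diepoxybisabol-7(14)-ene | C=C([C@H](C[C@@H]1OC1(C)C)OC(=O)/C(C)=C\C)[C@@H]1C[C@@H]2O[C@]2(C)[C@H](OC(=O)C(C)P(=O)(OCC(F)(F)F)OCC(F)(F)F)[C@@H]1OC(C)=O
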